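Amounts first: per litre of the first phase this flask holds 1.0 M of starting material and 1.05 M of reagent in the second phase, a ratio of 1.05. The starting material is therefore the limiting reagent, and the ceiling of the curve of x, the fraction reacted, is its whole charge.

- south-west: starting material 1 M; reagent in the second phase 1.05 M; the very flask that is asked about, followed so far
- flask: starting material 1.0 M; reagent in the second phase 1.05 M; time 4.0 min; volume of the second phase over the first 0.50

south-west run (percent of the starting material charged)

| time / s | target / % | starting material / % |
|---|---|---|
| 10.0 | 1.0 | 99.5 |
| 12.0 | 1.3 | 99.0 |
| 20.0 | 2.6 | 96.8 |
| 25.0 | 4.2 | 96.1 |
| 40.0 | 8.3 | 91.6 |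
| 60.0 | 13.8 | 86.1 |
| 90.0 | 22.3 | 77.5 |

(each reading ± 0.3 percentage points)

- amount of target and product in the second phase together at 4.0 min, in percent of the starting material charged
- part of the starting material charged that has reacted at 4.0 min

- target is meant together with its product in the second phase
- in the second phase: reagent in the second phase, product in the second phase; everything else is in the first
- charges count per volume of the first phase; a concentration in a rate is the amount of a species over the volume of its own phase; every rate counts per litre of the first phase
- the earlier runs hold the two phases in the same ratio of volumes as the flask asked about

The south-west run is this same flask, followed so far. Its first target reading gives an opening slope of 0.00100 s⁻¹ of the charge. The last stretch of starting material reads a climb in x of 0.00287 s⁻¹, and that line drawn back meets zero at 11.5 s, which I read as the knee.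

Past the knee I write the slope as κ times a times b, with a the starting material left and b the reagent left, both in units of the starting material charged. This κ is my wearing-down constant. Over the last stretch x averages 0.182, so κ reads 0.00404 s⁻¹.

From a reading of 22.5% reacted at 90.0 s, holding the slope of that moment gives 0.612. Putting the middle of the stretch back in gives 0.447, then 0.512, then 0.486. I commit to that last value for both answers.

The forecast says 55% and 55%, holding that “something is building up”; my figure is lower.

The flask gives 47.0% for y and 49.6% for cv.

    reagent in the reaction phase ⇌ reagent in the second phase, rate k1*([reagent in the reaction phase] - [reagent in the second phase]/K1) per volume of the first phase (partition coefficient = 0.670, kL = 0.00980 s⁻¹)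
    starting material + reagent in the reaction phase → target (k = 0.00590 M⁻¹ s⁻¹)
    target ⇌ product in the second phase, rate k3*([target] - [product in the second phase]/K3) per volume of the first phase (partition coefficient = 1.20, kL = 0.00140 s⁻¹)
    target → decomposed product (k = 4.60 × 10⁻⁴ s⁻¹)
    reagent in the reaction phase → decomposition product (k = 4.20 × 10⁻⁶ s⁻¹)

At 49.6% the rule puts the slope at 4.0 min at 0.00113 s⁻¹, down from 0.00287 s⁻¹. The wearing away of the reagent in the second phase is the main reason that y in this flask stays short of the whole charge: without it y reaches 85.7%, not 47.0%. For the neighbour charged with 0.60 M of starting material, each fraction reacted takes less reagent; assuming the same x at 90.0 s and b still counted in units of 1.0 M, the rounds give 0.552, then 0.528, and that neighbour gives 54.8% for cv.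

The numbers in the tables are simulated from invented constants; scatter was added.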